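**Retrosynthetic overview**

1. The strategy rests on the only stereocentre, the lactol carbon of the five-membered ring D (bonded to ring B carbon B6, to H, to OH and to the lactone oxygen). It epimerises by ring opening to the B6-formyl B5-carboxylic acid, so it is carried as a C–B bond and oxidised to C–OH with retention in the last step. Labels: B1 ether oxygen, B2 ester oxygen, B3 H, B4 OH, B5 lactone carbonyl, B6 lactol carbon; ring A is the formyl-methoxy-methyl benzene, ring C the seven-membered lactone.
2. The C–B bond and the acyl–O bond of ring D are disconnected together to the B6-aldehyde/B5-methyl ester depsidone 22 and bis(pinacolato)diboron (copper boryl addition, then lactonisation).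
3. In 22 the B6 aldehyde is unmasked last from a propenyl group, so that the ring A aldehyde is the only aldehyde present when it is converted into its acetal; ring C is disconnected at the lactone to hydroxy acid 16.
4. The diaryl ether is disconnected by SNAr between phenol 8 (single free hydroxyl at B1, allyl at B6 from a Claisen rearrangement) and fluoride 14 (flanked by formyl and ester). The ether is made before the lactone so that the B1/B2 regiochemistry cannot be scrambled by acyl migration.
5. Order of ring formation: rings A and B come from the two benzene starting materials, ring C is closed in step 10 and ring D in step 15.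

Key step: step 15

Remark on the chemistry: the enantiomer of DTBM-SEGPHOS that delivers the (R)-boronate at this aryl aldehyde is used in step 15.

**Route**

Step 1
Reactants: 1 methyl 5-bromo-2,4-dihydroxybenzoate
Product: 2 methyl 5-bromo-2,4-bis(methoxymethoxy)benzoate
Conditions: NaH, MOMCl, DMF, 0 °C → rt
Reagents that add atoms: chloromethyl methyl ether, COCCl
Why: Williamson-type O-alkylation of both sodium phenoxides gives the MOM ethers at the future B2 and B4 oxygens, NaH being strong enough to break the hydrogen bond of the 2-hydroxyl to the ester.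

Step 2
Reactants: 2 methyl 5-bromo-2,4-bis(methoxymethoxy)benzoate, 3 bis(pinacolato)diboron
Product: 5 methyl 5-hydroxy-2,4-bis(methoxymethoxy)benzoate, via aryl pinacol boronate 4 (not isolated)
Conditions: Pd(dppf)Cl2 (3 mol%), KOAc, 1,4-dioxane, 90 °C; then NaBO3·4H2O, THF–H2O, rt
Reagents that add atoms: sodium perborate, [Na+].[O-]OB=O
Why: Miyaura borylation of the aryl bromide followed by oxidation of the aryl boronate in the same flask places the hydroxyl on the future ether carbon B1 at the position fixed by the bromine atom.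

Step 3
Reactants: 5 methyl 5-hydroxy-2,4-bis(methoxymethoxy)benzoate
Product: 6 methyl 2,4-bis(methoxymethoxy)-5-(prop-2-enyloxy)benzoate
Conditions: allyl bromide, K2CO3, acetone, reflux
Reagents that add atoms: allyl bromide, C=CCBr
Why: Williamson etherification of the only free phenol gives the allyl aryl ether needed for the rearrangement.

Step 4
Reactants: 6 methyl 2,4-bis(methoxymethoxy)-5-(prop-2-enyloxy)benzoate
Product: 8 methyl 3-hydroxy-4,6-bis(methoxymethoxy)-2-(prop-2-enyl)benzoate, via cyclohexadienone 7 (not isolated)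
Conditions: N,N-diethylaniline, 190 °C
Reagents that add atoms: none
Why: Aromatic Claisen rearrangement ([3,3]-sigmatropic shift) can deliver the allyl group only to the one free ortho position, the carbon next to the ester (future B6), and tautomerisation of the dienone sets the B1 hydroxyl free as the single phenol.

Step 5
Reactants: 9 3-fluoro-5-methylanisole
Product: 10 4-bromo-3-fluoro-5-methylanisole
Conditions: NBS, MeCN, 0 °C → rt
Reagents that add atoms: N-bromosuccinimide, O=C1CCC(=O)N1Br
Why: Electrophilic aromatic bromination with NBS in acetonitrile is expected to go para to the methoxy group, which marks the carbon that will carry the ring A carboxyl.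

Step 6
Reactants: 10 4-bromo-3-fluoro-5-methylanisole
Product: 13 3-bromo-2-fluoro-6-methoxy-4-methylbenzaldehyde, via aryllithium 11 (not isolated), via lithium hemiaminal alkoxide 12 (not isolated)
Conditions: LiN(iPr)2, THF, −78 °C; then DMF, −78 °C → 0 °C; 1 M HCl
Reagents that add atoms: N,N-dimethylformamide, CN(C)C=O
Why: Directed ortho-metalation removes the most acidic ring proton, the one between fluorine and methoxy (an amide base avoids bromine–lithium exchange), and formylation of the aryllithium with DMF installs the ring A aldehyde.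

Step 7
Reactants: 13 3-bromo-2-fluoro-6-methoxy-4-methylbenzaldehyde
Product: 14 4-methoxybenzyl 2-fluoro-3-formyl-4-methoxy-6-methylbenzoate
Conditions: Pd(OAc)2 (3 mol%), Xantphos (6 mol%), CO (1 atm), 4-methoxybenzyl alcohol, Et3N, toluene, 90 °C
Reagents that add atoms: carbon monoxide, [C-]#[O+]; 4-methoxybenzyl alcohol, COc1ccc(CO)cc1
Why: Palladium-catalysed alkoxycarbonylation of the aryl bromide (oxidative addition, CO insertion, alcoholysis of the acyl palladium) gives an acid-labile ester and tolerates the aldehyde and the fluoride.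

Step 8
Reactants: 8 methyl 3-hydroxy-4,6-bis(methoxymethoxy)-2-(prop-2-enyl)benzoate, 14 4-methoxybenzyl 2-fluoro-3-formyl-4-methoxy-6-methylbenzoate
Product: 15 4-methoxybenzyl 3-formyl-4-methoxy-2-[3-(methoxycarbonyl)-4,6-bis(methoxymethoxy)-2-(prop-2-enyl)phenoxy]-6-methylbenzoate
Conditions: Cs2CO3, DMF, 60 °C
Reagents that add atoms: none
Why: Nucleophilic aromatic substitution (addition–elimination) at a fluoride activated by an ortho formyl and an ortho ester group, with a phenol that has a single free hydroxyl, can form the diaryl ether only at B1.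

Step 9
Reactants: 15 the diaryl ether of step 8
Product: 16 3-formyl-2-[4,6-dihydroxy-3-(methoxycarbonyl)-2-(prop-2-enyl)phenoxy]-4-methoxy-6-methylbenzoic acid
Conditions: TFA–CH2Cl2 (1:3), anisole, 0 °C → rt
Reagents that add atoms: none
Why: Acidolysis ionises the 4-methoxybenzyl ester (the cation is trapped by anisole) and cleaves both aryl MOM acetals in one operation, while the allyl group, not conjugated with ring B, is not protonated.

Step 10
Reactants: 16 the hydroxy acid of step 9
Product: 17 methyl 4-formyl-8-hydroxy-3-methoxy-1-methyl-11-oxo-6-(prop-2-enyl)-11H-dibenzo[b,e][1,4]dioxepine-7-carboxylate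
Conditions: EDC·HCl, DMAP (cat.), CH2Cl2 (0.01 M), rt
Reagents that add atoms: none
Why: Steglich-type carbodiimide lactonisation closes the seven-membered ring C through the B2 hydroxyl held next to the activated acid by the diaryl ether; the B4 hydroxyl cannot reach the acid and is tied up in a hydrogen bond to the B5 ester.

Step 11
Reactants: 17 the depsidone of step 10
Product: 18 methyl 4-formyl-3-methoxy-8-(methoxymethoxy)-1-methyl-11-oxo-6-(prop-2-enyl)-11H-dibenzo[b,e][1,4]dioxepine-7-carboxylate
Conditions: MOMCl, iPr2NEt, CH2Cl2, 0 °C → 40 °C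
Reagents that add atoms: chloromethyl methyl ether, COCCl
Why: O-Alkylation of the B4 phenol under amine base, which does not open the aryl lactone, restores the MOM ether so that no acidic proton is present in the borylation.

Step 12
Reactants: 18 the MOM ether of step 11
Product: 19 methyl 4-(dimethoxymethyl)-3-methoxy-8-(methoxymethoxy)-1-methyl-11-oxo-6-(prop-2-enyl)-11H-dibenzo[b,e][1,4]dioxepine-7-carboxylate
Conditions: HC(OMe)3, PPTS (cat.), MeOH–CH2Cl2, rt
Reagents that add atoms: trimethyl orthoformate, COC(OC)OC; methanol, CO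
Why: Acid-catalysed acetalisation with the orthoformate as water scavenger masks the ring A aldehyde, the only aldehyde present at this stage, under conditions too mild for the MOM ether or the lactone.

Step 13
Reactants: 19 the acetal of step 12
Product: 20 methyl 4-(dimethoxymethyl)-3-methoxy-8-(methoxymethoxy)-1-methyl-11-oxo-6-[(E)-prop-1-enyl]-11H-dibenzo[b,e][1,4]dioxepine-7-carboxylate
Conditions: RuHCl(CO)(PPh3)3 (5 mol%), toluene, 80 °C
Reagents that add atoms: none
Why: Alkene isomerisation by the ruthenium hydride (hydrometalation, then beta-hydride elimination) moves the double bond into conjugation with ring B under neutral conditions; its geometry is of no consequence because it is cleaved next.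

Step 14
Reactants: 20 the propenyl depsidone of step 13
Product: 22 methyl 4-(dimethoxymethyl)-6-formyl-3-methoxy-8-(methoxymethoxy)-1-methyl-11-oxo-11H-dibenzo[b,e][1,4]dioxepine-7-carboxylate, via racemic syn diol 21 (not isolated)
Conditions: OsO4 (2 mol%), NaIO4, 2,6-lutidine, 1,4-dioxane–H2O (3:1), rt
Reagents that add atoms: osmium tetroxide, O=[Os](=O)(=O)=O; sodium periodate, [Na+].[O-]I(=O)(=O)=O
Why: Lemieux–Johnson oxidation (dihydroxylation, then periodate cleavage of the diol) unveils the B6 aldehyde, the lutidine buffer keeping the acetal and the MOM ether intact.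

Step 15
Reactants: 22 the B6-aldehyde B5-methyl ester depsidone of step 14, 3 bis(pinacolato)diboron
Product: 24 (1R)-11-(dimethoxymethyl)-10-methoxy-4-(methoxymethoxy)-8-methyl-1-(4,4,5,5-tetramethyl-1,3,2-dioxaborolan-2-yl)-1,3-dihydro-7H-isobenzofuro[4,5-b][1,4]benzodioxepine-3,7-dione, via copper alkoxide 23 (not isolated)
Conditions: CuCl (5 mol%), DTBM-SEGPHOS (6 mol%) of the required handedness, KOtBu (10 mol%), THF, 0 °C → rt, no protic additive
Reagents that add atoms: none
Why: Proposed new method: the monovalent copper boryl complex formed from CuCl, KOtBu, the bisphosphine and 3 inserts the B6 aldehyde C=O with boron on carbon and copper on oxygen (alkoxide 23), and this alkoxide attacks the neighbouring B5 methyl ester and expels methoxide, which 3 takes up as MeOBpin, so the copper boryl is regenerated and no free alkoxide accumulates to open ring C; the closest known reaction types are the copper-catalysed enantioselective 1,2-borylation of aldehydes with chiral bisphosphines and the addition–lactonisation of 2-formylbenzoates to 3-substituted phthalides. Ring D is closed by a 5-exo-trig acyl substitution that forms the lactone acyl–O bond. The new stereocentre, the boron-bearing carbon, is set in the insertion step by the chiral pocket of DTBM-SEGPHOS on copper, which differentiates the two faces of the aldehyde; the (R)-boronate has the spatial arrangement of the (S)-lactol. The step needs chemoselectivity for one carbonyl, secured by the acetal on the ring A aldehyde and by the inertness of the esters to insertion, and it needs ring closure to outrun the shift of boron from carbon to oxygen, secured by the ester sitting ortho to the alkoxide and by leaving out any proton source.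

Step 16
Reactants: 24 the (R)-boryl phthalide of step 15
Product: 25 (1R)-4-hydroxy-10-methoxy-8-methyl-3,7-dioxo-1-(4,4,5,5-tetramethyl-1,3,2-dioxaborolan-2-yl)-1,3-dihydro-7H-isobenzofuro[4,5-b][1,4]benzodioxepine-11-carbaldehyde
Conditions: TFA–CH2Cl2–H2O (10:10:1), 0 °C → rt
Reagents that add atoms: water, O
Why: Acid hydrolysis removes the dimethyl acetal and the MOM ether, while the C–B centre holds because an alpha-acyloxy boronate has no ring-opening pathway and pinacol boronates resist Brønsted acid.

Step 17
Reactants: 25 the deprotected boryl phthalide of step 16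
Product: 27 (1S)-1,4-dihydroxy-10-methoxy-8-methyl-3,7-dioxo-1,3-dihydro-7H-isobenzofuro[4,5-b][1,4]benzodioxepine-11-carbaldehyde (CNP0216483.1), via borate ester 26 (not isolated)
Conditions: Me3NO (anhydrous), THF, 0 °C → rt; then pH 5 phosphate buffer, 0 °C
Reagents that add atoms: trimethylamine N-oxide, C[N+](C)(C)[O-]
Why: Amine N-oxide oxidation of the C–B bond (oxygen adds to boron, carbon migrates from boron to oxygen with retention) gives borate 26 with the lactol oxygen still capped, and hydrolysis of its B–O bond in cold, slightly acidic buffer, which also protonates the trimethylamine, should release the (S)-lactol without forming the ring-opening lactol anion.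

**Compound list**

1 | methyl 5-bromo-2,4-dihydroxybenzoate | COC(=O)c1cc(Br)c(O)cc1O | starting material
2 | methyl 5-bromo-2,4-bis(methoxymethoxy)benzoate | COC(=O)c1cc(Br)c(OCOC)cc1OCOC | intermediate
3 | bis(pinacolato)diboron | CC1(C)OB(B2OC(C)(C)C(C)(C)O2)OC1(C)C | starting material
4 | methyl 2,4-bis(methoxymethoxy)-5-(4,4,5,5-tetramethyl-1,3,2-dioxaborolan-2-yl)benzoate (aryl pinacol boronate, not isolated) | COC(=O)c1cc(B2OC(C)(C)C(C)(C)O2)c(OCOC)cc1OCOC | intermediate
5 | methyl 5-hydroxy-2,4-bis(methoxymethoxy)benzoate | COC(=O)c1cc(O)c(OCOC)cc1OCOC | intermediate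
6 | methyl 2,4-bis(methoxymethoxy)-5-(prop-2-enyloxy)benzoate | COC(=O)c1cc(OCC=C)c(OCOC)cc1OCOC | intermediate
7 | methyl 2,4-bis(methoxymethoxy)-5-oxo-6-(prop-2-enyl)cyclohexa-1,3-diene-1-carboxylate (racemic dienone, not isolated) | COC(=O)C1=C(OCOC)C=C(OCOC)C(=O)C1CC=C | intermediate
8 | methyl 3-hydroxy-4,6-bis(methoxymethoxy)-2-(prop-2-enyl)benzoate | COC(=O)c1c(CC=C)c(O)c(OCOC)cc1OCOC | intermediate
9 | 3-fluoro-5-methylanisole | COc1cc(C)cc(F)c1 | starting material
10 | 4-bromo-3-fluoro-5-methylanisole | COc1cc(C)c(Br)c(F)c1 | intermediate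
11 | (3-bromo-2-fluoro-6-methoxy-4-methylphenyl)lithium (not isolated) | COc1cc(C)c(Br)c(F)c1[Li] | intermediate
12 | lithium (3-bromo-2-fluoro-6-methoxy-4-methylphenyl)(dimethylamino)methanolate (not isolated) | COc1cc(C)c(Br)c(F)c1C(O[Li])N(C)C | intermediate
13 | 3-bromo-2-fluoro-6-methoxy-4-methylbenzaldehyde | COc1cc(C)c(Br)c(F)c1C=O | intermediate
14 | 4-methoxybenzyl 2-fluoro-3-formyl-4-methoxy-6-methylbenzoate | COc1cc(C)c(C(=O)OCc2ccc(OC)cc2)c(F)c1C=O | intermediate
15 | 4-methoxybenzyl 3-formyl-4-methoxy-2-[3-(methoxycarbonyl)-4,6-bis(methoxymethoxy)-2-(prop-2-enyl)phenoxy]-6-methylbenzoate | COc1cc(C)c(C(=O)OCc2ccc(OC)cc2)c(Oc2c(CC=C)c(C(=O)OC)c(OCOC)cc2OCOC)c1C=O | intermediate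
16 | 3-formyl-2-[4,6-dihydroxy-3-(methoxycarbonyl)-2-(prop-2-enyl)phenoxy]-4-methoxy-6-methylbenzoic acid | COc1cc(C)c(C(=O)O)c(Oc2c(CC=C)c(C(=O)OC)c(O)cc2O)c1C=O | intermediate
17 | methyl 4-formyl-8-hydroxy-3-methoxy-1-methyl-11-oxo-6-(prop-2-enyl)-11H-dibenzo[b,e][1,4]dioxepine-7-carboxylate | COc1cc(C)c2c(c1C=O)Oc1c(cc(O)c(C(=O)OC)c1CC=C)OC2=O | intermediate
18 | methyl 4-formyl-3-methoxy-8-(methoxymethoxy)-1-methyl-11-oxo-6-(prop-2-enyl)-11H-dibenzo[b,e][1,4]dioxepine-7-carboxylate | COc1cc(C)c2c(c1C=O)Oc1c(cc(OCOC)c(C(=O)OC)c1CC=C)OC2=O | intermediate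
19 | methyl 4-(dimethoxymethyl)-3-methoxy-8-(methoxymethoxy)-1-methyl-11-oxo-6-(prop-2-enyl)-11H-dibenzo[b,e][1,4]dioxepine-7-carboxylate | COc1cc(C)c2c(c1C(OC)OC)Oc1c(cc(OCOC)c(C(=O)OC)c1CC=C)OC2=O | intermediate
20 | methyl 4-(dimethoxymethyl)-3-methoxy-8-(methoxymethoxy)-1-methyl-11-oxo-6-[(E)-prop-1-enyl]-11H-dibenzo[b,e][1,4]dioxepine-7-carboxylate | COc1cc(C)c2c(c1C(OC)OC)Oc1c(cc(OCOC)c(C(=O)OC)c1/C=C/C)OC2=O | intermediate
21 | methyl 4-(dimethoxymethyl)-6-[(1R*,2R*)-1,2-dihydroxypropyl]-3-methoxy-8-(methoxymethoxy)-1-methyl-11-oxo-11H-dibenzo[b,e][1,4]dioxepine-7-carboxylate (racemic, one enantiomer drawn, not isolated) | COc1cc(C)c2c(c1C(OC)OC)Oc1c(cc(OCOC)c(C(=O)OC)c1[C@@H](O)[C@@H](C)O)OC2=O | intermediate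
22 | methyl 4-(dimethoxymethyl)-6-formyl-3-methoxy-8-(methoxymethoxy)-1-methyl-11-oxo-11H-dibenzo[b,e][1,4]dioxepine-7-carboxylate (key-step precursor) | COc1cc(C)c2c(c1C(OC)OC)Oc1c(cc(OCOC)c(C(=O)OC)c1C=O)OC2=O | intermediate
23 | (R)-configured copper alkoxide of the alpha-boryl alcohol at the B6 carbon of 22, ligand on copper omitted (not isolated) | COc1cc(C)c2c(c1C(OC)OC)Oc1c(cc(OCOC)c(C(=O)OC)c1[C@H](O[Cu])B1OC(C)(C)C(C)(C)O1)OC2=O | intermediate
24 | (1R)-11-(dimethoxymethyl)-10-methoxy-4-(methoxymethoxy)-8-methyl-1-(4,4,5,5-tetramethyl-1,3,2-dioxaborolan-2-yl)-1,3-dihydro-7H-isobenzofuro[4,5-b][1,4]benzodioxepine-3,7-dione (key-step product) | COc1cc(C)c2c(c1C(OC)OC)Oc1c(cc(OCOC)c3c1[C@@H](B1OC(C)(C)C(C)(C)O1)OC3=O)OC2=O | intermediate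
25 | (1R)-4-hydroxy-10-methoxy-8-methyl-3,7-dioxo-1-(4,4,5,5-tetramethyl-1,3,2-dioxaborolan-2-yl)-1,3-dihydro-7H-isobenzofuro[4,5-b][1,4]benzodioxepine-11-carbaldehyde | COc1cc(C)c2c(c1C=O)Oc1c(cc(O)c3c1[C@@H](B1OC(C)(C)C(C)(C)O1)OC3=O)OC2=O | intermediate
26 | (1S)-4-hydroxy-10-methoxy-8-methyl-3,7-dioxo-1-[(4,4,5,5-tetramethyl-1,3,2-dioxaborolan-2-yl)oxy]-1,3-dihydro-7H-isobenzofuro[4,5-b][1,4]benzodioxepine-11-carbaldehyde (borate ester, not isolated) | COc1cc(C)c2c(c1C=O)Oc1c(cc(O)c3c1[C@@H](OB1OC(C)(C)C(C)(C)O1)OC3=O)OC2=O | intermediate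
27 | (1S)-1,4-dihydroxy-10-methoxy-8-methyl-3,7-dioxo-1,3-dihydro-7H-isobenzofuro[4,5-b][1,4]benzodioxepine-11-carbaldehyde | COc1cc(C)c2c(c1C=O)Oc1c(cc(O)c3c1[C@@H](O)OC3=O)OC2=O | target

**Step count and risks**

Total step count: 17. Longest linear sequence: 14 steps (steps 1–4, then 8–17); the ring A branch (steps 5–7) joins at step 8.

Steps most likely to fail:

1. Step 15. The process at risk is the face selection at an aldehyde flanked by two ortho substituents, together with a shift of boron from carbon to oxygen, or an alkoxide attack on ring C, that competes with closure of ring D. The fallback gives up the C–B surrogate, sets out from 22 and comes back at 27. Aqueous acid (2 M HCl–dioxane, 60 °C) removes the acetal and the MOM ether and, through the hydrate of the neighbouring aldehyde, turns the B5 methyl ester into the racemic lactol F1. An acylative dynamic kinetic resolution of this equilibrating lactol (chiral isothiourea catalyst HyperBTM in the enantiomeric form that acylates the (S)-epimer, isobutyric anhydride, iPr2NEt, CHCl3, low temperature) should give the configurationally stable (S)-phthalidyl isobutyrate F2. Deacylation at the acyl–O bond under neutral enzymatic conditions (immobilised Candida antarctica lipase B, pH 6 buffer–MTBE, 5 °C) then releases 27.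

2. Step 8. The process at risk is a slow substitution, because both the phenoxide and the fluoride carbon are flanked by two substituents, which gives time for attack of the phenoxide on the ester or the aldehyde. The fallback reverses the order of the two bond formations on ring A; it sets out from 8 and 13 and comes back at 15. Phenol 8 displaces the fluoride of bromo aldehyde 13 (Cs2CO3, DMF, 90 °C), where the second neighbour of the fluoride is a bromine atom and no acyl transfer can compete, to give the bromo diaryl ether F3. Palladium-catalysed alkoxycarbonylation of F3 (Pd(OAc)2, Xantphos, CO, 4-methoxybenzyl alcohol, Et3N, toluene, 100 °C) then gives 15.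

3. Step 17. The process at risk is epimerisation of the freed lactol by ring opening, triggered by the trimethylamine formed in the oxidation or during the hydrolysis of the borate. The fallback avoids any amine; it sets out from 25 and comes back at 27. KHF2 (MeCN–H2O, rt) converts the pinacol boronate into the potassium trifluoroborate F4, and Oxone (2KHSO5·KHSO4·K2SO4, acetone–H2O, 0 °C, a few minutes) oxidises its C–B bond with retention at slightly acidic pH to give 27.

**Further compounds**

F1 | step 15 | racemic 1,4-dihydroxy-10-methoxy-8-methyl-3,7-dioxo-1,3-dihydro-7H-isobenzofuro[4,5-b][1,4]benzodioxepine-11-carbaldehyde | COc1cc(C)c2c(c1C=O)Oc1c(cc(O)c3c1C(O)OC3=O)OC2=O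
F2 | step 15 | (1S)-11-formyl-4-hydroxy-10-methoxy-8-methyl-3,7-dioxo-1,3-dihydro-7H-isobenzofuro[4,5-b][1,4]benzodioxepin-1-yl 2-methylpropanoate | COc1cc(C)c2c(c1C=O)Oc1c(cc(O)c3c1[C@@H](OC(=O)C(C)C)OC3=O)OC2=O
F3 | step 8 | methyl 3-(2-bromo-6-formyl-5-methoxy-3-methylphenoxy)-4,6-bis(methoxymethoxy)-2-(prop-2-enyl)benzoate | COc1cc(C)c(Br)c(Oc2c(CC=C)c(C(=O)OC)c(OCOC)cc2OCOC)c1C=O
F4 | step 17 | potassium [(1R)-11-formyl-4-hydroxy-10-methoxy-8-methyl-3,7-dioxo-1,3-dihydro-7H-isobenzofuro[4,5-b][1,4]benzodioxepin-1-yl]trifluoroborate | COc1cc(C)c2c(c1C=O)Oc1c(cc(O)c3c1[C@@H]([B-](F)(F)F)OC3=O)OC2=O.[K+]
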